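The route grows the benzenoid ring of the indole onto a ready-made pyrrole. In that ring C4 carries OMe and C6 carries Br, with bare C5 between them. This 1,3-pattern is read as an enol ether (C4=C5) facing a bromoalkyne (C6≡C7). Making the C5–C6 bond by Lewis-acid cycloisomerisation closes the six-membered ring and sets both substituents in one operation, so no arene halogenation or O-alkylation is needed later. The precursor is an N-phenylsulfonylpyrrole with bromoethynyl at C2 and 1-methoxyvinyl at C3. The iodooxazole–pyrrole arm is then attached at indole C3 by formylation, TosMIC annulation, double iodination and a C2-selective Suzuki coupling.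

Key step: step 6

Remark: the target has no stereocentre and no stereogenic double bond, so no step has to control configuration. LDA, LiHMDS and TBAF are taken as purchased solutions.

Step 1
Reactants: 1 3-acetyl-1-(phenylsulfonyl)pyrrole
Product: 2 3-(1,1-dimethoxyethyl)-1-(phenylsulfonyl)pyrrole
Conditions: HC(OMe)3 (3 equiv), p-TsOH·H2O (5 mol %), MeOH, 50 °C; Et3N quench
Reagents that add atoms: trimethyl orthoformate, COC(OC)OC
Why: Acid-catalysed ketalisation of an aryl methyl ketone, pulled to completion by the orthoester as water scavenger, masks the enolisable ketone for the coming base steps and already stores the future C4 methoxy group, while the N-sulfonyl group is inert to the mild acid.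

Step 2
Reactants: 2 3-(1,1-dimethoxyethyl)-1-(phenylsulfonyl)pyrrole
Product: 4 3-(1,1-dimethoxyethyl)-1-(phenylsulfonyl)pyrrole-2-carbaldehyde, via 2-lithiopyrrole 3 (not isolated)
Conditions: LDA (1.2 equiv), THF, −78 °C, 1 h; DMF (3 equiv), −78 → 0 °C; H2O
Reagents that add atoms: N,N-dimethylformamide, CN(C)C=O; lithium diisopropylamide, CC(C)N([Li])C(C)C (lithium of 3 only)
Why: Directed ortho-metalation and formylation: C2–H lies between the sulfonylated nitrogen and the ketal, both of which can chelate lithium, and because amide-base metalation is reversible through diisopropylamine the doubly chelated C2-lithio species 3 should accumulate and be trapped by DMF.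

Step 3
Reactants: 4 3-(1,1-dimethoxyethyl)-1-(phenylsulfonyl)pyrrole-2-carbaldehyde; 5 carbon tetrabromide
Product: 6 2-(2,2-dibromovinyl)-3-(1,1-dimethoxyethyl)-1-(phenylsulfonyl)pyrrole
Conditions: 5 (2 equiv), PPh3 (4 equiv), CH2Cl2, 0 °C; Et3N (2 equiv); then 4, −78 → 0 °C; hexane, filtration through Et3N-washed silica
Reagents that add atoms: none
Why: Ramirez dibromoolefination (first half of the Corey–Fuchs sequence) with preformed Ph3P=CBr2 is general for aromatic aldehydes, and the added triethylamine buffers the acidic bromophosphonium species that could otherwise unmask the dimethyl ketal.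

Step 4
Reactants: 6 2-(2,2-dibromovinyl)-3-(1,1-dimethoxyethyl)-1-(phenylsulfonyl)pyrrole
Product: 7 2-(bromoethynyl)-3-(1,1-dimethoxyethyl)-1-(phenylsulfonyl)pyrrole
Conditions: DBU (2.5 equiv), MeCN, rt
Reagents that add atoms: none
Why: Base-induced anti E2 dehydrobromination of an aryl-conjugated 1,1-dibromoalkene is a standard entry to 1-bromoalkynes, and the non-nucleophilic amidine leaves sulfonamide and ketal untouched.

Step 5
Reactants: 7 2-(bromoethynyl)-3-(1,1-dimethoxyethyl)-1-(phenylsulfonyl)pyrrole
Product: 8 2-(bromoethynyl)-3-(1-methoxyvinyl)-1-(phenylsulfonyl)pyrrole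
Conditions: Me3SiOTf (1.3 equiv), i-Pr2NEt (1.6 equiv), CH2Cl2, −20 °C → rt; aq. NaHCO3; short plug of basic alumina
Reagents that add atoms: none
Why: Silyl-triflate-mediated elimination of methanol from a ketal: Me3SiOTf ionises one methoxy group to an oxocarbenium ion and the hindered amine removes a proton from the methyl group, the only adjacent C–H site, so a single enol ether forms under non-acidic conditions that spare the bromoalkyne.

Step 6
Reactants: 8 2-(bromoethynyl)-3-(1-methoxyvinyl)-1-(phenylsulfonyl)pyrrole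
Product: 9 6-bromo-4-methoxy-1-(phenylsulfonyl)indole
Conditions: InCl3 (10 mol %), 2,6-di-tert-butylpyridine (15 mol %), 4 Å MS, toluene, 60–80 °C
Reagents that add atoms: none
Why: Proposed new method: InCl3 acts as a π-acid on the bromoalkyne, the electron-rich CH2 terminus of the enol ether (future C5) bonds to the bromine-bearing alkyne carbon (future C6) to leave an oxocarbenium ion at C4 and a vinyl–indium bond at C7, and proton loss from C5 followed by protodemetalation at C7 gives the aromatic ring, so the step is a pure isomerisation. The closest known reaction types are the metal-catalysed carbocyclisation of enol ethers onto ortho-alkynyl groups that furnishes naphthol ethers and the InCl3-catalysed cycloisomerisation of ortho-(haloethynyl)biaryls that keeps the halogen on its original carbon, but the pairing of an enol ether with a bromoalkyne on a pyrrole core is untested. The single new ring, the benzenoid ring of the indole, closes in the 6-endo-dig mode and no stereocentre arises. Site selectivity at the nucleophile is fixed by enol ether polarity (only C5 is nucleophilic), and 6-endo closure should beat 5-exo closure at C7 because the splayed exocyclic bonds at pyrrole C2 and C3 make a fused five-membered ring strained, bromine lone pairs stabilise cationic character at C6, and only the 6-endo path ends in an arene. Bromine stays on C6 because a main-group halide such as InCl3 does not form the metal vinylidene through which AuCl or PtCl2 can shift halogen to C7. The sulfonyl group damps the pyrrole carbons as rival nucleophiles and weakens donation towards C7, while the hindered pyridine and the sieves stop stray HCl or water from hydrolysing the enol ether yet still relay the proton.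

Step 7
Reactants: 9 6-bromo-4-methoxy-1-(phenylsulfonyl)indole
Product: 10 6-bromo-4-methoxy-1H-indole
Conditions: NaOH (3 M aq., 5 equiv), 1,4-dioxane, 80 °C
Reagents that add atoms: none
Why: Hydroxide attacks sulfur and expels the indolide in a standard sulfonamide hydrolysis of N-sulfonylindoles, the methanol-free medium avoids methyl benzenesulfonate and thus N-methylation, and the aryl bromide and aryl ether are inert.

Step 8
Reactants: 10 6-bromo-4-methoxy-1H-indole
Product: 12 6-bromo-4-methoxy-1H-indole-3-carbaldehyde, via iminium chloride 11 (not isolated)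
Conditions: POCl3 (1.2 equiv), DMF, 0 °C → rt; then 2 M aq. NaOH, rt → 50 °C
Reagents that add atoms: N,N-dimethylformamide, CN(C)C=O; water, O; phosphoryl chloride, O=P(Cl)(Cl)Cl (chloride counter-ion of 11 only)
Why: Vilsmeier–Haack formylation of a free N–H indole takes place at C3, its most nucleophilic carbon, ahead of the methoxy-activated benzenoid positions, and basic hydrolysis of iminium salt 11 releases the aldehyde.

Step 9
Reactants: 12 6-bromo-4-methoxy-1H-indole-3-carbaldehyde; 13 p-toluenesulfonylmethyl isocyanide (TosMIC)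
Product: 14 5-(6-bromo-4-methoxy-1H-indol-3-yl)oxazole
Conditions: 13 (1.3 equiv), K2CO3 (2.5 equiv), MeOH, reflux
Reagents that add atoms: none
Why: Van Leusen oxazole synthesis: the TosMIC anion adds to the aldehyde, the alkoxide closes onto the isocyanide carbon and loss of toluenesulfinate aromatises the ring to a 5-substituted oxazole, a sequence that tolerates unprotected indole-3-carbaldehydes.

Step 10
Reactants: 14 5-(6-bromo-4-methoxy-1H-indol-3-yl)oxazole
Product: 15 5-[6-bromo-4-methoxy-1-(triisopropylsilyl)indol-3-yl]oxazole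
Conditions: TIPSCl (1.2 equiv), NaH (1.2 equiv), THF, 0 °C → rt
Reagents that add atoms: chlorotriisopropylsilane, CC(C)[Si](Cl)(C(C)C)C(C)C
Why: N-silylation of the indolide removes the acidic N–H before the amide-base steps, and the bulky silyl group shields indole C2 and C7 and withstands LiHMDS and aqueous carbonate.

Step 11
Reactants: 15 5-[6-bromo-4-methoxy-1-(triisopropylsilyl)indol-3-yl]oxazole
Product: 19 5-[6-bromo-4-methoxy-1-(triisopropylsilyl)indol-3-yl]-2,4-diiodooxazole, via lithium isocyanoenolate 16 (not isolated), via 4-iodooxazole 17 (not isolated), via 2-lithio-4-iodooxazole 18 (not isolated)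
Conditions: LiHMDS (1.2 equiv), THF/DMPU, −78 °C; I2 (1.1 equiv), −78 → −40 °C; LiHMDS (1.5 equiv), −78 °C; I2 (1.5 equiv), −78 → 0 °C; aq. Na2S2O3
Reagents that add atoms: iodine, II; lithium hexamethyldisilazide, [Li]N([Si](C)(C)C)[Si](C)(C)C (lithium of 16 and 18 only)
Why: Oxazole deprotonation–iodination: in the presence of DMPU the C2-lithiated 5-substituted oxazole reacts as its ring-opened isocyano enolate 16 at the carbon that becomes C4 and re-closes to 17, whose remaining acidic C2–H is then lithiated and iodinated in the same flask, while LiHMDS causes no bromine–lithium exchange.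

Step 12
Reactants: 19 5-[6-bromo-4-methoxy-1-(triisopropylsilyl)indol-3-yl]-2,4-diiodooxazole; 20 [1-(tert-butoxycarbonyl)pyrrol-2-yl]boronic acid
Product: 21 tert-butyl 2-{5-[6-bromo-4-methoxy-1-(triisopropylsilyl)indol-3-yl]-4-iodooxazol-2-yl}pyrrole-1-carboxylate
Conditions: 20 (1.2 equiv), Pd(PPh3)4 (5 mol %), Na2CO3 (2 M aq., 2 equiv), 1,4-dioxane, 60 °C
Reagents that add atoms: none
Why: Site-selective Suzuki–Miyaura coupling: oxidative addition of zerovalent palladium is fastest at the unhindered C2–I bond flanked by O and N, slower at the C4–I bond crowded by the 4-methoxyindolyl group, and slowest at the aryl C–Br bond.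

Step 13
Reactants: 21 tert-butyl 2-{5-[6-bromo-4-methoxy-1-(triisopropylsilyl)indol-3-yl]-4-iodooxazol-2-yl}pyrrole-1-carboxylate
Product: 23 5-(6-bromo-4-methoxy-1H-indol-3-yl)-4-iodo-2-(1H-pyrrol-2-yl)oxazole (CNP0134885.0), via N-Boc pyrrole 22 (not isolated)
Conditions: TBAF/AcOH (1:1, 1.2 equiv), THF, 0 °C; then K2CO3 (3 equiv), MeOH, rt
Reagents that add atoms: none
Why: Fluoride-induced N-desilylation followed by carbonate-catalysed methanolysis of the acyl-like pyrrole carbamate removes both groups without acid, which avoids protodeiodination of the electron-rich iodooxazole.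

Compound list
1 | 3-acetyl-1-(phenylsulfonyl)pyrrole | CC(=O)c1ccn(S(=O)(=O)c2ccccc2)c1 | starting material
2 | 3-(1,1-dimethoxyethyl)-1-(phenylsulfonyl)pyrrole | COC(C)(OC)c1ccn(S(=O)(=O)c2ccccc2)c1 | intermediate
3 | 3-(1,1-dimethoxyethyl)-2-lithio-1-(phenylsulfonyl)pyrrole | [Li]c1c(C(C)(OC)OC)ccn1S(=O)(=O)c1ccccc1 | intermediate
4 | 3-(1,1-dimethoxyethyl)-1-(phenylsulfonyl)pyrrole-2-carbaldehyde | COC(C)(OC)c1ccn(S(=O)(=O)c2ccccc2)c1C=O | intermediate
5 | carbon tetrabromide | BrC(Br)(Br)Br | starting material
6 | 2-(2,2-dibromovinyl)-3-(1,1-dimethoxyethyl)-1-(phenylsulfonyl)pyrrole | COC(C)(OC)c1ccn(S(=O)(=O)c2ccccc2)c1C=C(Br)Br | intermediate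
7 | 2-(bromoethynyl)-3-(1,1-dimethoxyethyl)-1-(phenylsulfonyl)pyrrole | COC(C)(OC)c1ccn(S(=O)(=O)c2ccccc2)c1C#CBr | intermediate
8 | 2-(bromoethynyl)-3-(1-methoxyvinyl)-1-(phenylsulfonyl)pyrrole | COC(=C)c1ccn(S(=O)(=O)c2ccccc2)c1C#CBr | intermediate
9 | 6-bromo-4-methoxy-1-(phenylsulfonyl)indole | COc1cc(Br)cc2c1ccn2S(=O)(=O)c1ccccc1 | intermediate
10 | 6-bromo-4-methoxy-1H-indole | COc1cc(Br)cc2[nH]ccc12 | intermediate
11 | (6-bromo-4-methoxy-1H-indol-3-yl)methylidene-dimethylammonium chloride | COc1cc(Br)cc2[nH]cc(C=[N+](C)C)c12.[Cl-] | intermediate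
12 | 6-bromo-4-methoxy-1H-indole-3-carbaldehyde | COc1cc(Br)cc2[nH]cc(C=O)c12 | intermediate
13 | p-toluenesulfonylmethyl isocyanide | Cc1ccc(S(=O)(=O)C[N+]#[C-])cc1 | starting material
14 | 5-(6-bromo-4-methoxy-1H-indol-3-yl)oxazole | COc1cc(Br)cc2[nH]cc(-c3cnco3)c12 | intermediate
15 | 5-[6-bromo-4-methoxy-1-(triisopropylsilyl)indol-3-yl]oxazole | COc1cc(Br)cc2c1c(-c1cnco1)cn2[Si](C(C)C)(C(C)C)C(C)C | intermediate
16 | lithium (Z)-1-[6-bromo-4-methoxy-1-(triisopropylsilyl)indol-3-yl]-2-isocyanoethenolate | COc1cc(Br)cc2c1c(/C(O[Li])=C/[N+]#[C-])cn2[Si](C(C)C)(C(C)C)C(C)C | intermediate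
17 | 5-[6-bromo-4-methoxy-1-(triisopropylsilyl)indol-3-yl]-4-iodooxazole | COc1cc(Br)cc2c1c(-c1ocnc1I)cn2[Si](C(C)C)(C(C)C)C(C)C | intermediate
18 | 5-[6-bromo-4-methoxy-1-(triisopropylsilyl)indol-3-yl]-4-iodo-2-lithiooxazole | COc1cc(Br)cc2c1c(-c1oc([Li])nc1I)cn2[Si](C(C)C)(C(C)C)C(C)C | intermediate
19 | 5-[6-bromo-4-methoxy-1-(triisopropylsilyl)indol-3-yl]-2,4-diiodooxazole | COc1cc(Br)cc2c1c(-c1oc(I)nc1I)cn2[Si](C(C)C)(C(C)C)C(C)C | intermediate
20 | [1-(tert-butoxycarbonyl)pyrrol-2-yl]boronic acid | CC(C)(C)OC(=O)n1cccc1B(O)O | starting material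
21 | tert-butyl 2-{5-[6-bromo-4-methoxy-1-(triisopropylsilyl)indol-3-yl]-4-iodooxazol-2-yl}pyrrole-1-carboxylate | COc1cc(Br)cc2c1c(-c1oc(-c3cccn3C(=O)OC(C)(C)C)nc1I)cn2[Si](C(C)C)(C(C)C)C(C)C | intermediate
22 | tert-butyl 2-[5-(6-bromo-4-methoxy-1H-indol-3-yl)-4-iodooxazol-2-yl]pyrrole-1-carboxylate | COc1cc(Br)cc2[nH]cc(-c3oc(-c4cccn4C(=O)OC(C)(C)C)nc3I)c12 | intermediate
23 | 5-(6-bromo-4-methoxy-1H-indol-3-yl)-4-iodo-2-(1H-pyrrol-2-yl)oxazole | COc1cc(Br)cc2[nH]cc(-c3oc(-c4ccc[nH]4)nc3I)c12 | target

Total step count: 13. Longest linear sequence: 13 steps (1 → 23).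

Steps most likely to fail

Step 6 (cycloisomerisation).
- What may go wrong: ring closure at the inner alkyne carbon instead of the outer one, migration of bromine along the alkyne, or acid-induced hydrolysis and oligomerisation of the enol ether before it cyclises.
- Fallback, from 6 back to 9: the same C5–C6 bond is closed pericyclically, without an alkyne.
- Dibromoalkene 6 is treated with Me3SiOTf/i-Pr2NEt as in step 5 to give 2-(2,2-dibromovinyl)-3-(1-methoxyvinyl)-1-(phenylsulfonyl)pyrrole F1. This is a 1,3,5-hexatriene whose central double bond is the pyrrole C2–C3 bond.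
- Heating in 1,2-dichlorobenzene at about 150–180 °C over powdered K2CO3 should cause thermal 6π-electrocyclisation to 6,6-dibromo-4-methoxy-1-(phenylsulfonyl)-5,6-dihydro-1H-indole F2. F2 loses HBr at once and aromatises to 9.
- Electrocyclisation of 2,3-dialkenylpyrroles with eliminative or oxidative aromatisation is an established indole synthesis. The position of bromine cannot drift because both halogens sit on C6.

Step 2 (C2 metalation).
- What may go wrong: loss of regiocontrol through metalation at the less hindered C5, or at the ortho position of the phenylsulfonyl ring.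
- Fallback, from 2 back to 4: the unwanted preference is used as a blocking step.
- LDA converts 2 into 3-(1,1-dimethoxyethyl)-5-lithio-1-(phenylsulfonyl)pyrrole F3, and Me3SiCl traps it as 3-(1,1-dimethoxyethyl)-1-(phenylsulfonyl)-5-(trimethylsilyl)pyrrole F4.
- With C5 occupied, a second metalation (LDA or LiTMP, THF, −78 °C) can only take the remaining α-position. It gives 3-(1,1-dimethoxyethyl)-2-lithio-1-(phenylsulfonyl)-5-(trimethylsilyl)pyrrole F5.
- DMF then gives 3-(1,1-dimethoxyethyl)-1-(phenylsulfonyl)-5-(trimethylsilyl)pyrrole-2-carbaldehyde F6.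
- Fluoride protodesilylation (TBAF, wet THF, 0 °C) of the α-silyl group, which is activated by the sulfonyl and formyl groups, returns 4.

Step 11 (double iodination).
- What may go wrong: iodine transfer to C2 rather than C4 in the first stage, which blocks the second stage. The reaction may also stall at mono-iodination because residual iodine consumes the second charge of base.
- Fallback, from 15 back to 21, bypassing step 12 as well: the order of events is reversed, and C4 is iodinated electrophilically rather than through an anion.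
- TMPZnCl·LiCl (THF, rt) metalates C2 without ring opening to give chloro{5-[6-bromo-4-methoxy-1-(triisopropylsilyl)indol-3-yl]oxazol-2-yl}zinc F7. Iodolysis gives 5-[6-bromo-4-methoxy-1-(triisopropylsilyl)indol-3-yl]-2-iodooxazole F8.
- F8 has only one C–I bond. Suzuki coupling with 20 under the conditions of step 12 gives tert-butyl 2-{5-[6-bromo-4-methoxy-1-(triisopropylsilyl)indol-3-yl]oxazol-2-yl}pyrrole-1-carboxylate F9.
- N-Iodosuccinimide (DMF, 0 °C → rt) then iodinates oxazole C4 to give 21. C4 is the usual site of halogenation in 2,5-diaryloxazoles. Here it is further activated as the terminus of the dienamine that runs from indole N1 through C2=C3 and oxazole C5=C4.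

Further compounds
F1 | step 6 | 2-(2,2-dibromovinyl)-3-(1-methoxyvinyl)-1-(phenylsulfonyl)pyrrole | COC(=C)c1ccn(S(=O)(=O)c2ccccc2)c1C=C(Br)Br
F2 | step 6 | 6,6-dibromo-4-methoxy-1-(phenylsulfonyl)-5,6-dihydro-1H-indole | COC1=C2C=CN(S(=O)(=O)c3ccccc3)C2=CC(Br)(Br)C1
F3 | step 2 | 3-(1,1-dimethoxyethyl)-5-lithio-1-(phenylsulfonyl)pyrrole | [Li]c1cc(C(C)(OC)OC)cn1S(=O)(=O)c1ccccc1
F4 | step 2 | 3-(1,1-dimethoxyethyl)-1-(phenylsulfonyl)-5-(trimethylsilyl)pyrrole | COC(C)(OC)c1cn(S(=O)(=O)c2ccccc2)c([Si](C)(C)C)c1
F5 | step 2 | 3-(1,1-dimethoxyethyl)-2-lithio-1-(phenylsulfonyl)-5-(trimethylsilyl)pyrrole | [Li]c1c(C(C)(OC)OC)cc([Si](C)(C)C)n1S(=O)(=O)c1ccccc1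
F6 | step 2 | 3-(1,1-dimethoxyethyl)-1-(phenylsulfonyl)-5-(trimethylsilyl)pyrrole-2-carbaldehyde | COC(C)(OC)c1cc([Si](C)(C)C)n(S(=O)(=O)c2ccccc2)c1C=O
F7 | step 11 | chloro{5-[6-bromo-4-methoxy-1-(triisopropylsilyl)indol-3-yl]oxazol-2-yl}zinc | COc1cc(Br)cc2c1c(-c1cnc([Zn]Cl)o1)cn2[Si](C(C)C)(C(C)C)C(C)C
F8 | step 11 | 5-[6-bromo-4-methoxy-1-(triisopropylsilyl)indol-3-yl]-2-iodooxazole | COc1cc(Br)cc2c1c(-c1cnc(I)o1)cn2[Si](C(C)C)(C(C)C)C(C)C
F9 | step 11 | tert-butyl 2-{5-[6-bromo-4-methoxy-1-(triisopropylsilyl)indol-3-yl]oxazol-2-yl}pyrrole-1-carboxylate | COc1cc(Br)cc2c1c(-c1cnc(-c3cccn3C(=O)OC(C)(C)C)o1)cn2[Si](C(C)C)(C(C)C)C(C)C
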